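**Strategy.** The route rests on cutting C2–C3 of the pyranone ring (ring C). C2 is an aldehyde-level carbon held between O1 and ring B, and C3 carries its own oxygen, so O1–C2–O3 can be stored as a seven-membered cyclic acetal of a 2'-hydroxy-α-hydroxyacetophenone with a vanillin unit. A chiral phosphoric acid then opens the acetal to an O1-oxocarbenium/enediol pair that recloses at carbon: C2 migrates from O3 to C3, the benzodioxepinone contracts to the chromanone and both stereocentres are set in one operation. The 5-O-prenyl ether blocks the second ortho oxygen and later delivers the C6 1,1-dimethylallyl group by Claisen rearrangement.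

Key step: step 6

Remarks on the chemistry (assumptions):
- Flavonoid numbering is used for all chromanones: O1, C2, C3, C4, C4a, C5 to C8, C8a; ring A is the fused arene, ring B the 2-aryl group, ring C the pyranone.
- The sense of induction of the chiral phosphoric acid in step 6 cannot be taken from a close precedent. The route is written for the catalyst enantiomer that favours the (2R,3R) product.

Step 1
Reactants: 1 1-(2,4,6-trihydroxyphenyl)ethanone
Product: 2 1-[2,6-dihydroxy-4-(triisopropylsilyloxy)phenyl]ethanone
Conditions: i-Pr3SiCl (1.05 equiv), imidazole (2.2 equiv), DMF, 0 °C to rt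
Reagents that add atoms: chlorotriisopropylsilane, CC(C)[Si](Cl)(C(C)C)C(C)C
Why: Silyl ether formation at a phenol; the para hydroxyl is the most acidic and the only one neither hydrogen-bonded to the ketone nor flanked by the acyl group, so one equivalent of the bulky chlorosilane should react there.

Step 2
Reactants: 2 1-[2,6-dihydroxy-4-(triisopropylsilyloxy)phenyl]ethanone; 3 3-methylbut-2-en-1-ol
Product: 4 1-[2-hydroxy-6-(3-methylbut-2-enyloxy)-4-(triisopropylsilyloxy)phenyl]ethanone
Conditions: PPh3, DIAD, THF, 0 °C to rt
Reagents that add atoms: none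
Why: Mitsunobu etherification, which alkylates hydrogen-bonded ortho-acyl phenols under neutral conditions; the two ortho hydroxyls of 2 are equivalent and the remaining one is held by chelation once the first is etherified, so the mono-ether should prevail.

Step 3
Reactants: 4 1-[2-hydroxy-6-(3-methylbut-2-enyloxy)-4-(triisopropylsilyloxy)phenyl]ethanone
Product: 6 2-hydroxy-1-[2-hydroxy-6-(3-methylbut-2-enyloxy)-4-(triisopropylsilyloxy)phenyl]ethanone, via dipotassium enolate phenoxide 5 (not isolated)
Conditions: KN(SiMe3)2 (2.3 equiv), THF, −78 °C; then 2-(phenylsulfonyl)-3-phenyloxaziridine, −78 °C; aq. NH4Cl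
Reagents that add atoms: 2-(phenylsulfonyl)-3-phenyloxaziridine (Davis reagent), O=S(=O)(c1ccccc1)N1OC1c1ccccc1
Why: Davis oxidation of a ketone enolate: two equivalents of base give the phenoxide–enolate dianion 5, whose enolate carbon attacks the electrophilic oxygen of the N-sulfonyloxaziridine, a reagent that leaves the trisubstituted alkene of the prenyl ether untouched.

Step 4
Reactants: 7 4-(tert-butyldimethylsilyloxy)-3-methoxybenzaldehyde
Product: 8 tert-butyl[4-(dimethoxymethyl)-2-methoxyphenoxy]dimethylsilane
Conditions: HC(OMe)3, pyridinium p-toluenesulfonate (PPTS, cat.), MeOH, rt; Et3N quench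
Reagents that add atoms: trimethyl orthoformate, COC(OC)OC
Why: Acid-catalysed acetalisation with an orthoformate turns the aldehyde carbon, the future C2, into a dimethyl acetal that exchanges its alkoxy groups under mild conditions, and the aryl silyl ether tolerates this.

Step 5
Reactants: 6 2-hydroxy-1-[2-hydroxy-6-(3-methylbut-2-enyloxy)-4-(triisopropylsilyloxy)phenyl]ethanone; 8 tert-butyl[4-(dimethoxymethyl)-2-methoxyphenoxy]dimethylsilane
Product: 9 racemic 2-[4-(tert-butyldimethylsilyloxy)-3-methoxyphenyl]-6-(3-methylbut-2-enyloxy)-8-(triisopropylsilyloxy)-4H-1,3-benzodioxepin-5-one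
Conditions: PPTS (10 mol %), CH2Cl2, 5 Å MS, 35 °C
Reagents that add atoms: none
Why: Acid-catalysed transacetalisation, in which the primary hydroxyl and then the ortho phenol of 6 replace the two methoxy groups while methanol is trapped by the sieves, should give the seven-membered cyclic acetal under conditions too mild to enolise the ketone; O1 is unambiguous because the other ortho oxygen is blocked as the prenyl ether, and the acetal carbon forms as a racemate that is ionised in step 6 anyway.

Step 6
Reactants: 9 racemic 2-[4-(tert-butyldimethylsilyloxy)-3-methoxyphenyl]-6-(3-methylbut-2-enyloxy)-8-(triisopropylsilyloxy)-4H-1,3-benzodioxepin-5-one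
Product: 11 (2R,3R)-2-[4-(tert-butyldimethylsilyloxy)-3-methoxyphenyl]-3-hydroxy-5-(3-methylbut-2-enyloxy)-7-(triisopropylsilyloxy)chroman-4-one, via oxocarbenium enediol ion pair 10 (not isolated)
Conditions: 3,3′-bis(2,4,6-triisopropylphenyl)-1,1′-binaphthyl-2,2′-diyl hydrogen phosphate [TRIP, 10 mol %, of the handedness required for the (2R,3R) product], toluene, 4 Å MS, 50 °C
Reagents that add atoms: none
Why: Proposed new method: the chiral phosphoric acid protonates O3 of the acetal and the C2–O3 bond ionises to an O1-aryl oxocarbenium ion (stabilised by the para-silyloxy group of ring B) held as an ion pair by the chiral phosphate, while the freed alpha-hydroxy ketone enolises towards C3 under the same acid (enediol, ion pair 10) and C3 adds to C2, so that C2 in effect migrates from O3 to C3 and the seven-membered acetal ring contracts to the pyranone. The closest known reaction types are the Petasis–Ferrier rearrangement (cyclic acetal to oxocarbenium/enolate pair to C–C bond), its chiral phosphoric acid catalysed aza variant, and the catalytic asymmetric oxa-Pictet–Spengler cyclisation, in which a tethered carbon nucleophile closes on an oxocarbenium–phosphate ion pair. Ring C closes by a 6-endo-trig attack on C2=O1 with the enol bond C3=C4 also inside the ring (6-(enolendo)-endo-trig, the mode of Pictet–Spengler and intramolecular Mannich closures). C2 is set by the catalyst, whose phosphate is hydrogen-bonded to the enediol hydroxyls and covers one face of the oxocarbenium carbon, and C3 follows from a chair-like transition state with the ring B aryl group and the 3-OH equatorial and is also the thermodynamic (trans) epimer, because C3 can equilibrate through the enol. The step needs C-attack through C3 after cleavage of C2–O3: cleavage of C2–O1 is a reversible dead end (C3 could then only close an oxirane) and O-attack merely returns 9, so all reversible paths drain into the C–C bond; the prenyl ether on the other ortho oxygen guarantees that only one phenol oxygen can hold C2, and attack through C3 instead of C4 of the enediol is favoured because it gives the six-membered conjugated aryl ketone without a quaternary centre.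

Step 7
Reactants: 11 (2R,3R)-2-[4-(tert-butyldimethylsilyloxy)-3-methoxyphenyl]-3-hydroxy-5-(3-methylbut-2-enyloxy)-7-(triisopropylsilyloxy)chroman-4-one
Product: 13 (2R,3R)-2-[4-(tert-butyldimethylsilyloxy)-3-methoxyphenyl]-3,5-dihydroxy-6-(2-methylbut-3-en-2-yl)-7-(triisopropylsilyloxy)chroman-4-one, via ortho-dienone 12 (not isolated)
Conditions: Eu(fod)3 [tris(6,6,7,7,8,8,8-heptafluoro-2,2-dimethyl-3,5-octanedionato)europium, 10 mol %], CHCl3, 60 °C
Reagents that add atoms: none
Why: Aromatic Claisen rearrangement ([3,3]-sigmatropic shift) catalysed by the europium chelate bound to the C4 carbonyl and the 5-O-allyl oxygen, a combination known to work on 5-O-prenyl flavanones at moderate temperature: the allyl unit is delivered with inversion of its termini to C6, the only free ortho position, and tautomerisation of dienone 12 gives the hydrogen-bonded 5-OH without touching C2 or C3.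

Step 8
Reactants: 13 (2R,3R)-2-[4-(tert-butyldimethylsilyloxy)-3-methoxyphenyl]-3,5-dihydroxy-6-(2-methylbut-3-en-2-yl)-7-(triisopropylsilyloxy)chroman-4-one
Product: 14 (2R,3R)-3,5,7-trihydroxy-2-(4-hydroxy-3-methoxyphenyl)-6-(2-methylbut-3-en-2-yl)chroman-4-one
Conditions: Bu4NF (2.5 equiv), AcOH (2.5 equiv), THF, 0 °C
Reagents that add atoms: none
Why: Fluoride cleavage of both aryl silyl ethers, buffered with acetic acid so that the phenoxides (in particular the 4'-phenoxide, which could open ring C through a quinone methide and epimerise C2) are protonated at once, should release the target with the C2/C3 configuration intact.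

**Compound list**

1 | 1-(2,4,6-trihydroxyphenyl)ethanone | CC(=O)c1c(O)cc(O)cc1O | starting material
2 | 1-[2,6-dihydroxy-4-(triisopropylsilyloxy)phenyl]ethanone | CC(=O)c1c(O)cc(O[Si](C(C)C)(C(C)C)C(C)C)cc1O | intermediate
3 | 3-methylbut-2-en-1-ol | CC(C)=CCO | starting material
4 | 1-[2-hydroxy-6-(3-methylbut-2-enyloxy)-4-(triisopropylsilyloxy)phenyl]ethanone | CC(=O)c1c(O)cc(O[Si](C(C)C)(C(C)C)C(C)C)cc1OCC=C(C)C | intermediate
5 | dipotassium enolate phenoxide of 4 (not isolated) | C=C([O-])c1c([O-])cc(O[Si](C(C)C)(C(C)C)C(C)C)cc1OCC=C(C)C.[K+].[K+] | intermediate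
6 | 2-hydroxy-1-[2-hydroxy-6-(3-methylbut-2-enyloxy)-4-(triisopropylsilyloxy)phenyl]ethanone | O=C(CO)c1c(O)cc(O[Si](C(C)C)(C(C)C)C(C)C)cc1OCC=C(C)C | intermediate
7 | 4-(tert-butyldimethylsilyloxy)-3-methoxybenzaldehyde | COc1cc(C=O)ccc1O[Si](C)(C)C(C)(C)C | starting material
8 | tert-butyl[4-(dimethoxymethyl)-2-methoxyphenoxy]dimethylsilane | COC(OC)c1ccc(O[Si](C)(C)C(C)(C)C)c(OC)c1 | intermediate
9 | racemic 2-[4-(tert-butyldimethylsilyloxy)-3-methoxyphenyl]-6-(3-methylbut-2-enyloxy)-8-(triisopropylsilyloxy)-4H-1,3-benzodioxepin-5-one | O=C1COC(c2ccc(O[Si](C)(C)C(C)(C)C)c(OC)c2)Oc2cc(O[Si](C(C)C)(C(C)C)C(C)C)cc(OCC=C(C)C)c21 | intermediate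
10 | oxocarbenium enediol ion pair (not isolated; cation shown, counter-ion is the phosphate of the catalyst) | OC=C(O)c1c(OCC=C(C)C)cc(O[Si](C(C)C)(C(C)C)C(C)C)cc1[O+]=Cc1ccc(O[Si](C)(C)C(C)(C)C)c(OC)c1 | intermediate
11 | (2R,3R)-2-[4-(tert-butyldimethylsilyloxy)-3-methoxyphenyl]-3-hydroxy-5-(3-methylbut-2-enyloxy)-7-(triisopropylsilyloxy)chroman-4-one | CC(C)=CCOc1cc(O[Si](C(C)C)(C(C)C)C(C)C)cc2c1C(=O)[C@H](O)[C@@H](c1ccc(O[Si](C)(C)C(C)(C)C)c(OC)c1)O2 | intermediate
12 | ortho-dienone, (2R,3R)-2-[4-(tert-butyldimethylsilyloxy)-3-methoxyphenyl]-3-hydroxy-6-(2-methylbut-3-en-2-yl)-7-(triisopropylsilyloxy)-2,3-dihydrochromene-4,5(6H)-dione (not isolated) | C=CC(C)(C)C1C(=O)C2=C(C=C1O[Si](C(C)C)(C(C)C)C(C)C)O[C@H](c1ccc(O[Si](C)(C)C(C)(C)C)c(OC)c1)[C@@H](O)C2=O | intermediate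
13 | (2R,3R)-2-[4-(tert-butyldimethylsilyloxy)-3-methoxyphenyl]-3,5-dihydroxy-6-(2-methylbut-3-en-2-yl)-7-(triisopropylsilyloxy)chroman-4-one | C=CC(C)(C)c1c(O[Si](C(C)C)(C(C)C)C(C)C)cc2c(c1O)C(=O)[C@H](O)[C@@H](c1ccc(O[Si](C)(C)C(C)(C)C)c(OC)c1)O2 | intermediate
14 | (2R,3R)-3,5,7-trihydroxy-2-(4-hydroxy-3-methoxyphenyl)-6-(2-methylbut-3-en-2-yl)chroman-4-one | C=CC(C)(C)c1c(O)cc2c(c1O)C(=O)[C@H](O)[C@@H](c1ccc(O)c(OC)c1)O2 | target

Total step count: 8. Longest linear sequence: 7 steps (steps 1, 2, 3, 5, 6, 7 and 8; step 4 prepares the acetal partner).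

**Steps most likely to fail**

1. Step 6 (Proposed new method).
   - What may go wrong: the ion pair may collapse with poor facial discrimination, giving low enantiomeric purity. Enolisation may be slower than re-closure or hydrolysis by adventitious water, so that 9 is returned or cleaved to 6 and 7. The enediol may close through C4 to a benzofuranol aldehyde. The acid may begin to cleave the allyl aryl ether.
   - Fallback with known chemistry, setting out from 9 and coming back at 11: the same C2–C3 closure is run without asymmetric induction as a Lewis acid mediated enolate–acetal aldol. Soft enolisation with TiCl4 and i-Pr2NEt in CH2Cl2 at −78 °C lets the chlorotitanium enolate add to the titanium-activated acetal. This should give the trans-flavanonol as a racemate, that is 11 together with its mirror image (2S,3S)-2-[4-(tert-butyldimethylsilyloxy)-3-methoxyphenyl]-3-hydroxy-5-(3-methylbut-2-enyloxy)-7-(triisopropylsilyloxy)chroman-4-one F1. Preparative chromatography on a chiral stationary phase (cellulose tris(3,5-dimethylphenylcarbamate)) removes F1 and returns 11.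

2. Step 5.
   - What may go wrong: the ring-closing acetal exchange is an equilibrium towards a seven-membered mixed aryl/alkyl acetal; it may stall at the open mixed acetal or at oligomers, or the acid may already trigger the racemic ring contraction.
   - Fallback, setting out from 6 (with 7 as the source of the benzyl unit) and coming back at 9: O1–C2 is made first by substitution and the acetal then by oxidation. Aldehyde 7 is reduced (NaBH4, MeOH) to [4-(tert-butyldimethylsilyloxy)-3-methoxyphenyl]methanol F2. F2 is converted (CBr4, PPh3, CH2Cl2) into [4-(bromomethyl)-2-methoxyphenoxy](tert-butyl)dimethylsilane F3. The phenol of 6 is alkylated chemoselectively over the primary alcohol (K2CO3, acetone) to give 1-[2-{[4-(tert-butyldimethylsilyloxy)-3-methoxyphenyl]methoxy}-6-(3-methylbut-2-enyloxy)-4-(triisopropylsilyloxy)phenyl]-2-hydroxyethanone F4. DDQ in dry CH2Cl2 over 4 Å MS at 0 °C then abstracts hydride from the electron-rich benzylic position, and the neighbouring primary hydroxyl traps the oxocarbenium ion to give 9. This is the oxidative benzylidene acetal formation known for alkoxybenzyl ethers of diols.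

3. Step 7.
   - What may go wrong: the lanthanide may bind the 3-OH/C4=O alpha-ketol unit instead of the C4=O/5-O pocket. The shift is then slow and, on forcing, the allyl unit may migrate on from C6 to C8 by a Cope shift, the prenyl ether may be cleaved, or C3 may epimerise.
   - Fallback, setting out from 9 and coming back at 13: the sigmatropic shift is moved in front of the ring contraction, onto a substrate without a free hydroxyl or a stereocentre to lose. Eu(fod)3 in CHCl3 converts 9 through the ortho-dienone 2-[4-(tert-butyldimethylsilyloxy)-3-methoxyphenyl]-7-(2-methylbut-3-en-2-yl)-8-(triisopropylsilyloxy)-4H-1,3-benzodioxepine-5,6(7H)-dione F5 into racemic 2-[4-(tert-butyldimethylsilyloxy)-3-methoxyphenyl]-6-hydroxy-7-(2-methylbut-3-en-2-yl)-8-(triisopropylsilyloxy)-4H-1,3-benzodioxepin-5-one F6. The acid-catalysed ring contraction of step 6, applied to F6, then passes through the oxocarbenium enediol ion pair F7 and gives 13 directly. The tert-alkyl group next to the free phenol is relied on to keep the acetal carbon from moving to that oxygen.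

**Further compounds**

F1 | step 6 | (2S,3S)-2-[4-(tert-butyldimethylsilyloxy)-3-methoxyphenyl]-3-hydroxy-5-(3-methylbut-2-enyloxy)-7-(triisopropylsilyloxy)chroman-4-one | CC(C)=CCOc1cc(O[Si](C(C)C)(C(C)C)C(C)C)cc2c1C(=O)[C@@H](O)[C@H](c1ccc(O[Si](C)(C)C(C)(C)C)c(OC)c1)O2
F2 | step 5 | [4-(tert-butyldimethylsilyloxy)-3-methoxyphenyl]methanol | COc1cc(CO)ccc1O[Si](C)(C)C(C)(C)C
F3 | step 5 | [4-(bromomethyl)-2-methoxyphenoxy](tert-butyl)dimethylsilane | COc1cc(CBr)ccc1O[Si](C)(C)C(C)(C)C
F4 | step 5 | 1-[2-{[4-(tert-butyldimethylsilyloxy)-3-methoxyphenyl]methoxy}-6-(3-methylbut-2-enyloxy)-4-(triisopropylsilyloxy)phenyl]-2-hydroxyethanone | O=C(CO)c1c(OCc2ccc(O[Si](C)(C)C(C)(C)C)c(OC)c2)cc(O[Si](C(C)C)(C(C)C)C(C)C)cc1OCC=C(C)C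
F5 | step 7 | 2-[4-(tert-butyldimethylsilyloxy)-3-methoxyphenyl]-7-(2-methylbut-3-en-2-yl)-8-(triisopropylsilyloxy)-4H-1,3-benzodioxepine-5,6(7H)-dione | C=CC(C)(C)C1C(=O)C2=C(C=C1O[Si](C(C)C)(C(C)C)C(C)C)OC(c1ccc(O[Si](C)(C)C(C)(C)C)c(OC)c1)OCC2=O
F6 | step 7 | racemic 2-[4-(tert-butyldimethylsilyloxy)-3-methoxyphenyl]-6-hydroxy-7-(2-methylbut-3-en-2-yl)-8-(triisopropylsilyloxy)-4H-1,3-benzodioxepin-5-one | O=C1COC(c2ccc(O[Si](C)(C)C(C)(C)C)c(OC)c2)Oc2cc(O[Si](C(C)C)(C(C)C)C(C)C)c(C(C)(C)C=C)c(O)c21
F7 | step 7 | oxocarbenium enediol ion pair from F6 (cation shown, counter-ion is the phosphate of the catalyst) | OC=C(O)c1c(O)c(C(C)(C)C=C)c(O[Si](C(C)C)(C(C)C)C(C)C)cc1[O+]=Cc1ccc(O[Si](C)(C)C(C)(C)C)c(OC)c1
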